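All runs were computed for an exercise; noise was put on by code.

Subtract the protic impurity from the partner before reading any curve.

common to all: solid substrate 0.38 M

| flask | partner | protic impurity | remark | time |
|---|---|---|---|---|
| Wednesday's | 1.2 equiv | 0.076 M | the very flask that is asked about, followed so far |  |
| Monday's | 1.2 equiv | 0.15 M | run made earlier |  |
| flask | 1.20 equiv | 0.0760 M |  | 20 min |

| run | time / min | target / % |
|---|---|---|
| Wednesday's | 0.833 | 9.7 |
| Wednesday's | 2.50 | 26.4 |
| Wednesday's | 5.00 | 45.6 |
| Wednesday's | 8.00 | 62.0 |
| Wednesday's | 10.0 | 71.9 |
| Monday's | 1.00 | 7.9 |
| Monday's | 2.00 | 16.5 |
| Monday's | 4.00 | 31.0 |
| Monday's | 8.00 | 50.6 |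
| Monday's | 15.0 | 64.0 |

(each reading ± 1 percentage point)

- target at 20 min, in percent of the solid substrate charged
- the change that raises the amount of target at 20 min, in percent of the solid substrate charged most ("none" if none brings more than 2 percentage points) (winter / noon / autumn / none)
- amount of target at 20 min, in percent of the solid substrate charged, after winter

- winter: doubling the solubility of the solid substrate, all else as stated
- noon: doubling the dissolution coefficient of the solid substrate, all else as stated
- autumn: doubling the amount of partner, all else as stated

- given per volume of solution although it is solid: solid substrate
- the earlier runs were read with a standard deviation of 1 percentage point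
- at the start none of the solid substrate is in solution

I set two amounts against each other: the partner left once the protic impurity has taken its equal amount, and the solid substrate charged. Their ratio I called the usable partner >99.9%, against 80.5% in Monday's flask. In Monday's flask the usable partner stood below the solid substrate charged, which made partner the limiting reagent there; in Wednesday's flask the two stood level. I took the usable partner as my ceiling for target in both flasks. The readings at 8.00 min stood in the ratio 1.23, the usable amounts in the ratio 1.24. In powers of ten, the unused share of usable partner fell one power in 19.0 min on Wednesday and 18.6 min on Monday, so I used one clock for both flasks. At 20 min, my reckoning gave 91.1%.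

The forecast gave 88%, below my figure. It named autumn and put winter at 95%: “Winter doubles the rate but stays capped by partner”.

    partner + protic impurity → quenched reagent (k = 0.330 /M/s)
    solid substrate ⇌ dissolved substrate, rate k2*(cs2 - [dissolved substrate]) while solid is left; crystals form when [dissolved substrate] > cs2 (solubility = 0.0590 M, k = 0.0820 /s)
    dissolved substrate + partner → target (k = 0.0440 /M/s)
    solid substrate + target → side product (k = 0.00180 /M/s)

The flask gave 85.4%, with autumn the best change and 92.5% after winter. Side product stood at 9.75% at 20.0 min, each counting as two. The usable partner less the 9.76% of the solid substrate charged still present as partner is 90.2%, which matches target plus half the side product, 90.3%. Target moved 5 points at 1.12 equiv of partner or 0.105 M of protic impurity, so a run at such a charge could prove the forecast wrong.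

The neighbour with 0.300 equiv of partner has a usable partner of 10.0%; it gave 6.19% of target.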